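If Tuesday's flask had stopped making target, I wanted its end state before anything else; how fast it got there could wait.

in all of them: solid substrate 0.18 M

| charge | reagent | temperature | remark | time |
|---|---|---|---|---|
| Tuesday's | 0.126 M | 80 °C | the very flask that is asked about, followed so far |  |
| Sunday's | 0.063 M | 65 °C | run made earlier |  |
| flask | 0.126 M | 80 °C |  | 8.0 d |

| run | time / h | target / % | solid substrate / % |
|---|---|---|---|
| Tuesday's | 10.0 | 40.4 | 41.8 |
| Tuesday's | 15.0 | 50.7 | 16.3 |
| Tuesday's | 20.0 | 51.9 | 3.6 |
| Tuesday's | 30.0 | 53.1 | 0.5 |
| Tuesday's | 50.0 | 53.4 | 0 |
| Tuesday's | 72.0 | 52.6 | 0.5 |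
| Tuesday's | 120 | 54.7 | 0 |
| Sunday's | 1.33 | 1.8 | 92.6 |
| Sunday's | 2.00 | 3.5 | 88.3 |
| Sunday's | 3.00 | 6.8 | 83.6 |
| Sunday's | 5.00 | 10.7 | 75.8 |
| Sunday's | 6.00 | 12.6 | 70.9 |
| Sunday's | 10.0 | 21.2 | 55.4 |
| Sunday's | 15.0 | 25.4 | 41.2 |

(standard deviation of a reading: 1 percentage point)

- elm: at 8.0 d raise the temperature by 10 K, then wait 2.5 d
- ash: at 8.0 d take out 90% of the target then present, then wait 2.5 d
- cedar: at 8.0 d add reagent, 50.0% of the amount charged, then wait 2.5 d
- maple: change nothing and wait 2.5 d more

- given per volume of solution although it is solid: solid substrate
- target that was removed still counts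
- candidate steps: solid substrate <-> dissolved substrate; dissolved substrate + reagent -> target; target <-> isomer of the product; solid substrate -> decomposition product
- at the start none of the solid substrate is in solution
- additions bring no volume worth counting

1. target, in percent of the solid substrate first charged, at 8.0 d
2. the remedy with the largest gain of target, or "none" below 2 percentage points (elm / ash / cedar / maple / none)
3. target present, with what was taken out counted in, in percent of the solid substrate first charged, after ash
4. target present, with what was taken out counted in, in percent of the solid substrate first charged, after cedar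

Between 15.0 h and 20.0 h Tuesday's solid substrate lost 13 percentage points, more than the 1.2 points that target gained. I therefore took reagent as the limiting reagent and reckoned the ceiling, the smaller of the reagent and solid charges as a fraction of the solid charge, which bounds target and isomer of the product together:

ceiling = 70.0%

The last four target readings gave the plateau, and the plateau gave target's share of the ceiling:

plateau = 53.4%; share = 76.4%

On Sunday's smaller ceiling that share gave 26.7%, and target had reached 25.4% at 15.0 h. I took the plateau as the reading at 8.0 d. For ash, the pair left behind would share out again: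

ash = 64.8%

Cedar raises the ceiling:

ceiling after cedar = 100%; target = 76.4%

That beat ash, while elm and maple left the ceiling where it stood.

The weak link was the remainder beyond the ceiling: cedar needed it to be dissolved substrate, not decomposition product. Solid fell by 0.0582 /h up to 10.0 h and by 0.0510 /h in the next stretch, with 41.8% or less remaining. A loss proportional to the solid slows with it, so I read the remainder as dissolved, unproved.

The forecast gave 53.5% (52.3% to 54.7%), cedar as the best remedy, 64.8% (59% to 68%) after ash and 75% (63% to 79%) after cedar, on the ground “which points to exhausted reagent”.

The flask gave 52.7%, 64.4% after ash and 75.0% after cedar, and cedar gained 22 points, more than ash's 12 points or elm's 0.12 points.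

    solid substrate ⇌ dissolved substrate, rate k1*(cs1 - [dissolved substrate]) while solid is left; crystals form when [dissolved substrate] > cs1 (solubility = 0.0670 M, k = 0.176 /h)
    dissolved substrate + reagent → target (k = 20.8 /M/h, Ea = 74.0 kJ/mol)
    target ⇌ isomer of the product (K = 0.329, k = 2.28 /h, Ea = 118 kJ/mol, ΔH = −1.00 kJ/mol)
    solid substrate → decomposition product (k = 3.94 × 10⁻⁴ /h, Ea = 122 kJ/mol)
    (constants at 80 °C)

The half-life of target by the forward step to isomer of the product, 0.30 h at 192 h, is far shorter than the 8.0 d waited. At that time Tuesday's flask holds reagent at 0% of its charge, target at 52.7%, isomer of the product at 17.3% and dissolved substrate at 29.7%.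

A neighbour flask with 0.32 M of reagent has 1.78 equiv of reagent, so its ceiling is 100% and the share gives 76.4% target. Computed, it holds 75.0% target and 24.7% isomer of the product.

The data are calculated from invented constants; scatter was added.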